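(The earlier runs and the new flask were generated by integration with constants of no real substance; the scatter is artificial.)

Start from a one-step world: a molecule waits, on average, a time set by one rate constant, then leaves. Put two such waits in a row, the second much the shorter, and follow one molecule through. The population of the second state over that of the first then holds near the ratio of the two waits, a quasi-steady state.

| flask | starting material | other conformer | remark | time |
|---|---|---|---|---|
| Friday's | 1 M | 0.50 equiv | the very flask that is asked about, followed so far |  |
| Wednesday's | 1 M | 0.75 equiv | run made earlier |  |
| flask | 1.0 M | 0.500 equiv |  | 15 d |

- Friday's (time / d: target / %, isomer of the product A / %): 0.625: 7.8, 20.0; 1.25: 8.2, 26.6; 2.08: 8.2, 29.9; 2.50: 7.3, 31.1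
- Wednesday's (time / d: target / %, isomer of the product A / %): 2.50: 6.9, 32.7; 5.00: 2.7, 28.9; 8.00: 2.2, 22.5; 10.0: 1.1, 19.1

(standard deviation of a reading: 0.5 percentage points)

1. ratio of target to isomer of the product A at 20 min
2. ratio of target to isomer of the product A at 15 d
3. which of target and isomer of the product A there is more of at 15 d



Suppose target is the short wait behind isomer of the product A, and ask how far that ratio moves if each given number is off. Take the charge first: in a first-order chain it scales both populations, and at 2.50 d Friday's run reads 0.235 and Wednesday's 0.211, so it matters little. Take the time next: Wednesday's ratios read 0.0934, 0.0978 and 0.0576, with no clear trend beyond their scatter, so going past the last reading matters little too. Now take the readings: the scatter is 2.62% of the last isomer of the product A but 45.5% of the last target, so the target readings matter most.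

Pool them, then. Summed target over summed isomer of the product A from 5.00 d on gives 0.0851, the tail ratio r, with scatter 0.0123. Commit to r for Friday's flask at 15 d.

The forecast gives 0.45, 0.045 and isomer of the product A, its late ratio below mine: “Target falls faster, but its tail is noisy”.

The flask gives 0.388 at 20 min and 0.0696 at 15 d, with isomer of the product A ahead.

    target ⇌ isomer of the product B (K = 20.0, k = 0.00330 /h)
    starting material ⇌ other conformer (K = 1.30, k = 0.00960 /h)
    2 other conformer → self-condensation product (k = 0.0580 /M/h)
    target ⇌ isomer of the product A (K = 0.400, k = 0.00180 /h)
    other conformer → isomer of the product A (k = 0.0780 /h)
    target → over-reaction product (k = 0.0650 /h)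
    starting material → target (k = 0.0150 /h)

At 15 d this flask holds 0.787% of target and 11.3% of isomer of the product A. Multiply that isomer by r and you get 0.962% of target. The neighbour charged with 1.20 equiv of other conformer ends at a ratio of 0.0694; r times its 10.6% of isomer of the product A gives 0.902% of target, and that flask holds 0.735%.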